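Target: (3R)-8-hydroxy-6-methoxy-3-(6-oxoundecyl)-3,4-dihydroisocoumarin, compound 25. The same compound numbers are used throughout and are collected in the list after the steps.

## Analysis of the target

Compound 25 is an arene (ring A: C4a, C5, C6, C7, C8, C8a) fused to a six-membered lactone (ring B: C1, O2, C3, C4, C4a, C8a), with an eleven-carbon chain C1' to C11' on C3 that carries a ketone at C6'. C3 is the only stereocentre and is R, so the task is absolute control with no second centre to lean on. The sensitive groups are the lactone (nucleophiles, strong base), the dialkyl ketone at C6' (organolithium reagents, amide bases) and the C8 phenol, which must end up different from the C6 methyl ether. The difficulties are the 1,2,3,5-substitution of ring A, with the carbonyl-bearing carbon C8a wedged between C8-O and C4a, the distinction of two oxygens on one ring, and a remote ketone that must stay masked through every organometallic step. The route rests on the neighbouring ring carbons C4a and C8a: C4a carries C4, which can come from a carbon nucleophile, C8a carries C1 at the oxidation level of an acyl electrophile, and the C8 oxygen sits next to C8a. That is the pattern left when a nucleophile adds to a 3-alkoxy aryne at the carbon remote from oxygen and the aryl anion beside oxygen is then captured by an electrophile. In addition C1, C4 and C3 with its oxygen are the carbonyl carbon, alpha carbon and carbinol carbon of a 3-hydroxy ester, so one enolate equivalent that already holds the stereocentre can supply both new ring bonds.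

## Retrosynthetic reasoning

**25 to 24.** The last bond cut is the O-CH3 bond at C8. Both ring oxygens come from a symmetric phenol and only become different once ring B exists, because the C8 oxygen is then peri to the C1 carbonyl and can be dealkylated under chelation control while C6 cannot. This allows the cheap symmetric phenol 1 to be used without early differentiation.

**24 to 22.** Ring B is opened at C1-O2 and C1 is reconnected to C4, which gives the benzocyclobutenone 22. In the forward sense an external alkoxide opens the strained ketone to the ortho-alkyl benzoate 23, and the C3 hydroxyl then closes ring B on that ester. Direct attack of the C3 oxygen on C1 of 22 is not relied on, because it would pass through a four-membered ring (O, C3, C4, C1) fused to the cyclobutenone. The relay through 23 reaches the same lactone through a six-membered transition state.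

**22 to 21.** The three masks (mixed acetal at C1, silyl ether on the C3 oxygen, dioxolane at C6') are removed together by aqueous acid. They are needed only for the strong bases of steps 11 and 12, so nothing is gained by keeping any of them longer, and freeing the C3 hydroxyl before base is applied removes a leaving group from the carbon next to C4.

**21 to 6 and 17 (key disconnection).** The C4a-C4 and C8a-C1 bonds are cut, which leads to aryne 19 (from iodo triflate 6) and ketene silyl acetal 17. Both ring A substituent bonds form in one operation, their regiochemistry is dictated by the C8 methoxy group, and C3 arrives already set. A cut at C4-C3 instead would require the stereocentre to be made during the coupling. The four-membered ring also stores the strain that later drives the opening to 23.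

**17 to 13.** Enol silylation leads back to ester 15 and silyl protection to hydroxy ester 14. The ester C1-C2 bond (target C1-C4) is then cut by carbonylative opening of epoxide 13 at its unsubstituted carbon. No bond to the stereocentre is touched, so its configuration is that of 13.

**13 to 7 and 8.** Epoxide 13 comes from racemic 12 by hydrolytic kinetic resolution, 12 from alkene 11 by epoxidation, and 11 from ketone 10 by ketalisation. The C5'-C6' bond of 10 is made by acylating Grignard reagent 9 (from bromide 7) with acid chloride 8. The ketone is masked before epoxidation to exclude Baeyer-Villiger oxidation and because it must be masked for steps 11 and 12 anyway.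

**6 to 1.** Triflate 6 comes from phenol 5. The iodine is placed between the phenol oxygen and a methoxy group by directed ortho metalation of carbamate 2 through aryllithium 3, followed by hydrolysis of 4. Electrophilic iodination of 1 itself would not distinguish this position from the one between the two methoxy groups.

## Alternatives that were turned down

**Alternative 1:** Ring B would be made by oxygen insertion into the C1-C3 bond of the racemic indanone A2 (5,7-dimethoxy-2-[5-(2-pentyl-1,3-dioxolan-2-yl)pentyl]indan-1-one). A flavin monooxygenase working in mildly basic buffer, where the alpha centre racemises, would oxidise one enantiomer with migration of C3 and give lactone A1 ((3R)-6,8-dimethoxy-3-[5-(2-pentyl-1,3-dioxolan-2-yl)pentyl]-3,4-dihydroisocoumarin). Acid and then step 15 would finish the synthesis.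
- For it: A2 is a few steps from a commercial indanone, the whole racemate can in principle be converted, and ring B and C3 are set together. It is clearly shorter than the chosen route and wastes no enantiomer.
- Against it: nothing in the substrate secures the outcome. The electron-rich dimethoxyaryl group is an intrinsically good migrating group and would lead to the chromanone A3 (6,8-dimethoxy-3-[5-(2-pentyl-1,3-dioxolan-2-yl)pentyl]chroman-2-one). Acceptance of a peri-methoxy group and a long lipophilic ketal chain, and the sense of enantioselection, cannot be argued from structure. The pH needed for racemisation is also one at which the product lactone can open.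
- Comparison: the chosen route is longer and loses half of epoxide 12, but its regiochemistry follows from the methoxy group and its configuration from the resolved epoxide 13.

**Alternative 2:** Ring A would be built by cutting C4a-C8a. The diketo-dioxinone A5 (6-{(6R)-6-[(tert-butyldimethylsilyl)oxy]-2,4-dioxo-11-(2-pentyl-1,3-dioxolan-2-yl)undecyl}-2,2-dimethyl-4H-1,3-dioxin-4-one) would cyclise with an amine base by aldol addition of C8a to the C4a ketone and dehydration to the resorcylate A4 (7-hydroxy-2,2-dimethyl-5-{(2R)-2-[(tert-butyldimethylsilyl)oxy]-7-(2-pentyl-1,3-dioxolan-2-yl)heptyl}-4H-1,3-benzodioxin-4-one). O-Methylation at C6, desilylation with closure of ring B on the dioxinone carbonyl, and ketal removal would give 25.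
- For it: the two ring oxygens are born different (C6 free, C8 inside the acetonide), so no selective demethylation is needed and the C8 phenol appears as ring B closes. On this point it is stronger than the chosen route.
- Against it: A5 is a protected tetraketide that must be assembled by several acylations of sensitive enolates. Its C4a ketone has the silyloxy group in the beta position, so the amine base that triggers the aldol can also trigger elimination across C4-C3 and destroy the stereocentre. O-cyclisation competes with C-cyclisation.
- Comparison: the chosen route buys ring A ready-made and keeps C3 beta only to an ester, which is far less prone to elimination. The price is the final chelation-controlled demethylation.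

**Alternative 3:** Ring A would be built by cutting C4a-C5 and C8-C8a. The ynoate A7 (methyl (5R)-5-[(tert-butyldimethylsilyl)oxy]-10-(2-pentyl-1,3-dioxolan-2-yl)dec-2-ynoate) and the diene A8 (1,3-dimethoxy-1-(trimethylsilyloxy)buta-1,3-diene) would be heated, and dilute acid would then aromatise the adduct to the salicylate A6 (methyl 2-hydroxy-4-methoxy-6-{(2R)-2-[(tert-butyldimethylsilyl)oxy]-7-(2-pentyl-1,3-dioxolan-2-yl)heptyl}benzoate). Desilylation, lactonisation and ketal removal would give 25.
- For it: the polarities of the two partners match, the C8 phenol and C6 methyl ether come out correctly without any demethylation, and A7 is about two steps from epoxide 13. On step count and on the oxygenation pattern this is stronger than the chosen route.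
- Against it: A7 is an internal alkyne with one activating group and an alkyl substituent on the reacting carbon, so it is a poor dienophile. The temperatures it needs are those at which the ketene-acetal diene A8 decomposes or adds in conjugate fashion without closing the ring.
- Comparison: in the chosen route the ring-forming partner is an aryne, whose reactivity does not depend on activation of the two-carbon partner, and both bonds form at −78 °C.

Key step: step 12

Remark on the chemistry: the hydrolytic kinetic resolution is assumed to follow its usual sense for terminal alkyl oxiranes, the (R,R)-catalyst leaving the (R)-epoxide; if the opposite sense were found, the (S,S)-catalyst would be used. The descriptor R holds from 13 to 25 because the priority order (oxygen, then the carbon that becomes C4, then the chain carbon) is the same in every intermediate.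

## Route

Step 1
Reactants: 1 3,5-dimethoxyphenol
Product: 2 3,5-dimethoxyphenyl N,N-diethylcarbamate
Conditions: ClCONEt2, K2CO3, MeCN, reflux
Reagents that add atoms: N,N-diethylcarbamoyl chloride, CCN(CC)C(Cl)=O
Why: O-acylation of a phenol with a carbamoyl chloride; the carbamate is the strongest oxygen-based director for the next step.

Step 2
Reactants: 2 3,5-dimethoxyphenyl N,N-diethylcarbamate
Product: 4 2-iodo-3,5-dimethoxyphenyl N,N-diethylcarbamate, via aryllithium 3 (not isolated)
Conditions: s-BuLi, TMEDA, THF, −78 °C; then I2, THF, −78 °C
Reagents that add atoms: iodine, II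
Why: Directed ortho metalation; the position between the carbamate and a methoxy group is activated by both and should be lithiated in preference to the one between two methoxy groups, and quenching cold with iodine avoids the anionic ortho-Fries shift.

Step 3
Reactants: 4 2-iodo-3,5-dimethoxyphenyl N,N-diethylcarbamate
Product: 5 2-iodo-3,5-dimethoxyphenol
Conditions: NaOH, EtOH-H2O, reflux; then aq. HCl
Reagents that add atoms: none
Why: Base hydrolysis of an aryl carbamate by attack at the carbonyl; the electron-rich aryl iodide is inert to hydroxide.

Step 4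
Reactants: 5 2-iodo-3,5-dimethoxyphenol
Product: 6 2-iodo-3,5-dimethoxyphenyl trifluoromethanesulfonate
Conditions: Tf2O, pyridine, CH2Cl2, 0 °C
Reagents that add atoms: trifluoromethanesulfonic anhydride, O=S(=O)(OS(=O)(=O)C(F)(F)F)C(F)(F)F
Why: Standard O-sulfonylation of a phenol; it installs the leaving group next to the iodine.

Step 5
Reactants: 7 7-bromohept-1-ene; 8 hexanoyl chloride
Product: 10 tridec-12-en-6-one, via Grignard reagent 9 (not isolated)
Conditions: Mg, THF; then 8, Fe(acac)3 (3 mol%), THF, −78 °C
Reagents that add atoms: none
Why: Iron-catalysed acylation of an alkyl Grignard reagent with an acid chloride, with Fe(acac)3 (a trivalent iron complex) as precatalyst; at −78 °C the reaction should stop at the ketone and the terminal alkene is inert.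

Step 6
Reactants: 10 tridec-12-en-6-one
Product: 11 2-(hept-6-en-1-yl)-2-pentyl-1,3-dioxolane
Conditions: HOCH2CH2OH, p-TsOH (cat.), toluene, reflux, Dean-Stark
Reagents that add atoms: ethane-1,2-diol, OCCO
Why: Acid-catalysed ketalisation driven by removal of water; it masks C6' against the peracid of step 7 and the bases of steps 11 and 12.

Step 7
Reactants: 11 2-(hept-6-en-1-yl)-2-pentyl-1,3-dioxolane
Product: 12 racemic 2-[5-(oxiran-2-yl)pentyl]-2-pentyl-1,3-dioxolane
Conditions: mCPBA, NaHCO3, CH2Cl2, 0 °C to rt
Reagents that add atoms: 3-chloroperoxybenzoic acid, OOC(=O)c1cccc(Cl)c1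
Why: Prilezhaev epoxidation of a terminal alkene; the hydrogen carbonate buffer protects the dioxolane from the acid formed.

Step 8
Reactants: 12 racemic 2-[5-(oxiran-2-yl)pentyl]-2-pentyl-1,3-dioxolane
Product: 13 (2R)-2-[5-(2-pentyl-1,3-dioxolan-2-yl)pentyl]oxirane
Conditions: (R,R)-(salen)Co(OAc) (0.5 mol%), H2O (0.55 equiv), THF, 0 °C to rt
Reagents that add atoms: none
Why: Hydrolytic kinetic resolution with the acetate of trivalent cobalt bearing the N,N'-bis(3,5-di-tert-butylsalicylidene)cyclohexane-1,2-diamine ligand; the catalyst should hydrolyse the (S)-epoxide and leave 13, which is where C3 of the target is set, at the cost of at most half of the material.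

Step 9
Reactants: 13 (2R)-2-[5-(2-pentyl-1,3-dioxolan-2-yl)pentyl]oxirane
Product: 14 methyl (3R)-3-hydroxy-8-(2-pentyl-1,3-dioxolan-2-yl)octanoate
Conditions: Co2(CO)8 (5 mol%), 3-hydroxypyridine (10 mol%), CO (40 bar), MeOH, THF, 60 °C
Reagents that add atoms: carbon monoxide, [C-]#[O+]; methanol, CO
Why: Cobalt-catalysed methoxycarbonylation of a terminal epoxide: the tetracarbonylcobaltate anion opens the ring at the unsubstituted carbon, and CO insertion and methanolysis give the 3-hydroxy ester; the C-O bond at the stereocentre is not broken, so configuration is retained.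

Step 10
Reactants: 14 methyl (3R)-3-hydroxy-8-(2-pentyl-1,3-dioxolan-2-yl)octanoate
Product: 15 methyl (3R)-3-[(tert-butyldimethylsilyl)oxy]-8-(2-pentyl-1,3-dioxolan-2-yl)octanoate
Conditions: TBSCl, imidazole, DMF, rt
Reagents that add atoms: tert-butyldimethylsilyl chloride, CC(C)(C)[Si](C)(C)Cl
Why: Standard silylation of a secondary alcohol; the ether withstands the amide base and n-BuLi of the next two steps.

Step 11
Reactants: 15 methyl (3R)-3-[(tert-butyldimethylsilyl)oxy]-8-(2-pentyl-1,3-dioxolan-2-yl)octanoate
Product: 17 tert-butyl({(1E,3R)-3-[(tert-butyldimethylsilyl)oxy]-1-methoxy-8-(2-pentyl-1,3-dioxolan-2-yl)oct-1-en-1-yl}oxy)dimethylsilane, via lithium enolate 16 (not isolated)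
Conditions: LiN(iPr)2, THF, −78 °C; then TBSCl, DMPU, −78 °C to rt; non-aqueous work-up
Reagents that add atoms: tert-butyldimethylsilyl chloride, CC(C)(C)[Si](C)(C)Cl
Why: Kinetic ester enolisation in THF and O-silylation give the ketene silyl acetal with the chain cis to methoxy; at −78 °C loss of silanolate from 16 should be slow, and the double-bond geometry does not matter because both carbons become sp3 centres that are erased later.

Step 12
Reactants: 6 2-iodo-3,5-dimethoxyphenyl trifluoromethanesulfonate; 17 ketene methyl silyl acetal from step 11
Product: 21 7-[(tert-butyldimethylsilyl)oxy]-8-{(1R)-1-[(tert-butyldimethylsilyl)oxy]-6-(2-pentyl-1,3-dioxolan-2-yl)hexyl}-3,5,7-trimethoxybicyclo[4.2.0]octa-1,3,5-triene (isomer mixture at the two sp3 ring carbons), via aryllithium 18 (not isolated), via aryne 19 (not isolated), via zwitterion 20 (not isolated)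
Conditions: 6 (1.5 equiv) and 17 premixed, n-BuLi (1.5 equiv, slow addition), THF, −78 °C
Reagents that add atoms: none
Why: Iodine-lithium exchange on 6 gives aryllithium 18, which loses lithium triflate at once to give aryne 19 with its triple bond between the future C4a and C8a. The C8 methoxy group polarises this bond inductively, so the nucleophilic carbon of 17 (future C4) adds to the remote carbon C4a and the negative charge develops at C8a beside oxygen; this is the regioselectivity the step needs, and the substrate secures it. The zwitterion 20, an aryl anion facing a methoxy-silyloxy carbenium ion, then collapses by 4-exo-trig attack of C8a on C1, which closes the four-membered ring in a stepwise polar [2+2] process. The closest known reaction type is the [2+2] cycloaddition of 3-alkoxy arynes, generated from ortho-iodoaryl triflates, with ketene silyl acetals to give benzocyclobutenone acetals. No stereocentre that is kept is created: C4 and the acetal carbon C1 form without control and are erased in steps 13 and 14, and C3 is a spectator set in step 8. Halogen-lithium exchange should outrun attack of n-BuLi on the silyl groups or the ketal, and premixing 6 and 17 lets the ketene acetal trap the aryne before it meets n-BuLi or 18.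

Step 13
Reactants: 21 benzocyclobutenone methyl silyl acetal from step 12
Product: 22 8-[(1R)-1-hydroxy-7-oxododecyl]-3,5-dimethoxybicyclo[4.2.0]octa-1,3,5-trien-7-one (epimer mixture at the ring sp3 carbon)
Conditions: 2 M aq. HCl, THF, rt
Reagents that add atoms: water, O
Why: Acid hydrolysis of a benzocyclobutenone acetal to the ketone, together with acid cleavage of the secondary silyl ether and the dioxolane; the four-membered ketone is stable to acid and its beta-hydroxyl should not eliminate, because the required enol would be a benzocyclobutadiene.

Step 14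
Reactants: 22 hydroxy diketone from step 13
Product: 24 (3R)-6,8-dimethoxy-3-(6-oxoundecyl)-3,4-dihydroisocoumarin, via hydroxy ester 23 (not isolated)
Conditions: NaOMe (1.2 equiv), MeOH-THF, 0 °C to rt
Reagents that add atoms: none
Why: Alkoxide cleavage of a benzocyclobutenone: methoxide adds to the strained C1 carbonyl and the tetrahedral alkoxide expels C4, which is protonated by methanol, to give the ortho-alkyl benzoate 23. The free C3 hydroxyl then lactonises on this ester by 6-exo-trig closure (ring B), as is routine for 2-(2-hydroxyalkyl)benzoates; C3 is not touched.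

Step 15
Reactants: 24 (3R)-6,8-dimethoxy-3-(6-oxoundecyl)-3,4-dihydroisocoumarin
Product: 25 (3R)-8-hydroxy-6-methoxy-3-(6-oxoundecyl)-3,4-dihydroisocoumarin
Conditions: BCl3, CH2Cl2, −78 to 0 °C; then H2O
Reagents that add atoms: none
Why: Chelation-controlled ether cleavage: boron binds the lactone carbonyl and the peri oxygen on C8, and chloride removes that methyl group, while the unchelated C6 methyl ether should survive at low temperature.

## Compound list

1 | 3,5-dimethoxyphenol | COc1cc(O)cc(OC)c1 | starting material
2 | 3,5-dimethoxyphenyl N,N-diethylcarbamate | CCN(CC)C(=O)Oc1cc(OC)cc(OC)c1 | intermediate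
3 | {2-[(diethylcarbamoyl)oxy]-4,6-dimethoxyphenyl}lithium | CCN(CC)C(=O)Oc1cc(OC)cc(OC)c1[Li] | intermediate (not isolated)
4 | 2-iodo-3,5-dimethoxyphenyl N,N-diethylcarbamate | CCN(CC)C(=O)Oc1cc(OC)cc(OC)c1I | intermediate
5 | 2-iodo-3,5-dimethoxyphenol | COc1cc(O)c(I)c(OC)c1 | intermediate
6 | 2-iodo-3,5-dimethoxyphenyl trifluoromethanesulfonate | COc1cc(OC)c(I)c(OS(=O)(=O)C(F)(F)F)c1 | intermediate
7 | 7-bromohept-1-ene | C=CCCCCCBr | starting material
8 | hexanoyl chloride | CCCCCC(Cl)=O | starting material
9 | hept-6-en-1-ylmagnesium bromide | C=CCCCCC[Mg]Br | intermediate (not isolated)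
10 | tridec-12-en-6-one | CCCCCC(=O)CCCCCC=C | intermediate
11 | 2-(hept-6-en-1-yl)-2-pentyl-1,3-dioxolane | C=CCCCCCC1(CCCCC)OCCO1 | intermediate
12 | racemic 2-[5-(oxiran-2-yl)pentyl]-2-pentyl-1,3-dioxolane | C1OC1CCCCCC2(CCCCC)OCCO2 | intermediate
13 | (2R)-2-[5-(2-pentyl-1,3-dioxolan-2-yl)pentyl]oxirane | C1O[C@@H]1CCCCCC2(CCCCC)OCCO2 | intermediate
14 | methyl (3R)-3-hydroxy-8-(2-pentyl-1,3-dioxolan-2-yl)octanoate | COC(=O)C[C@H](O)CCCCCC1(CCCCC)OCCO1 | intermediate
15 | methyl (3R)-3-[(tert-butyldimethylsilyl)oxy]-8-(2-pentyl-1,3-dioxolan-2-yl)octanoate | COC(=O)C[C@H](O[Si](C)(C)C(C)(C)C)CCCCCC1(CCCCC)OCCO1 | intermediate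
16 | lithium (1Z,3R)-3-[(tert-butyldimethylsilyl)oxy]-1-methoxy-8-(2-pentyl-1,3-dioxolan-2-yl)oct-1-en-1-olate | CO/C(O[Li])=C\[C@H](O[Si](C)(C)C(C)(C)C)CCCCCC1(CCCCC)OCCO1 | intermediate (not isolated)
17 | tert-butyl({(1E,3R)-3-[(tert-butyldimethylsilyl)oxy]-1-methoxy-8-(2-pentyl-1,3-dioxolan-2-yl)oct-1-en-1-yl}oxy)dimethylsilane | CO/C(O[Si](C)(C)C(C)(C)C)=C\[C@H](O[Si](C)(C)C(C)(C)C)CCCCCC1(CCCCC)OCCO1 | intermediate
18 | {2,4-dimethoxy-6-[(trifluoromethanesulfonyl)oxy]phenyl}lithium | COc1cc(OC)c([Li])c(OS(=O)(=O)C(F)(F)F)c1 | intermediate (not isolated)
19 | 3,5-dimethoxybenzyne (1,2-didehydro-3,5-dimethoxybenzene) | COC1=CC(OC)=CC#C1 | intermediate (not isolated)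
20 | zwitterion: aryl anion at C8a, methoxy(silyloxy)carbenium ion at C1, C4a-C4 bond formed | COc1cc(OC)[c-]c(c1)C([C@H](O[Si](C)(C)C(C)(C)C)CCCCCC1(CCCCC)OCCO1)C(OC)=[O+][Si](C)(C)C(C)(C)C | intermediate (not isolated)
21 | 7-[(tert-butyldimethylsilyl)oxy]-8-{(1R)-1-[(tert-butyldimethylsilyl)oxy]-6-(2-pentyl-1,3-dioxolan-2-yl)hexyl}-3,5,7-trimethoxybicyclo[4.2.0]octa-1,3,5-triene, isomer mixture at C7 and C8 | COc1cc(OC)c2c(c1)C([C@H](O[Si](C)(C)C(C)(C)C)CCCCCC1(CCCCC)OCCO1)C2(OC)O[Si](C)(C)C(C)(C)C | intermediate
22 | 8-[(1R)-1-hydroxy-7-oxododecyl]-3,5-dimethoxybicyclo[4.2.0]octa-1,3,5-trien-7-one, epimer mixture at C8 | COc1cc(OC)c2c(c1)C([C@H](O)CCCCCC(=O)CCCCC)C2=O | intermediate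
23 | methyl 2-[(2R)-2-hydroxy-8-oxotridecyl]-4,6-dimethoxybenzoate | COC(=O)c1c(OC)cc(OC)cc1C[C@H](O)CCCCCC(=O)CCCCC | intermediate (not isolated)
24 | (3R)-6,8-dimethoxy-3-(6-oxoundecyl)-3,4-dihydroisocoumarin | CCCCCC(=O)CCCCC[C@@H]1Cc2cc(OC)cc(OC)c2C(=O)O1 | intermediate
25 | (3R)-8-hydroxy-6-methoxy-3-(6-oxoundecyl)-3,4-dihydroisocoumarin | CCCCCC(=O)CCCCC[C@@H]1Cc2cc(OC)cc(O)c2C(=O)O1 | target

## Step count and weak points

Total: 15 steps. Longest linear sequence: 11 steps (steps 5 to 15, from 7 to 25); the aryne precursor 6 is made in a 4-step side arm (steps 1 to 4).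

Least certain steps, the key step first:

1. The key step, step 12. The hindered, alpha-substituted ketene acetal may capture the aryne too slowly. The aryne would then be consumed by n-BuLi, by aryllithium 18 or by a second aryne, and 18 may instead attack the sulfonyl group of unreacted 6. Regiocontrol could also erode if the bulky partner is forced toward the carbon next to oxygen. The fallback keeps the aromatic ring and the stereocentre but joins them by polar epoxide opening; it sets out from epoxide 13 and returns at lactone 24. 1-Bromo-3,5-dimethoxybenzene F1 is converted with Mg in THF into 3,5-dimethoxyphenylmagnesium bromide F2. With CuI (10 mol%) this should open 13 at the terminal carbon to give (2R)-1-(3,5-dimethoxyphenyl)-7-(2-pentyl-1,3-dioxolan-2-yl)heptan-2-ol F3. N-Bromosuccinimide in MeCN should brominate the position between the side chain and a methoxy group, para to the other methoxy group, to give the bromo alcohol F4. Two equivalents of n-BuLi at −78 °C give the dilithio species F5, CO2 gives the hydroxy acid F6, and aqueous HCl in THF closes ring B and removes the ketal to give 24.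

2. Step 14. The tetrahedral intermediate may break the C1-C8a bond instead of C1-C4, because an aryl anion beside the C8 methoxy group is also stabilised; this would lead to an arylacetate and no lactone. Closure of the hindered 2,6-disubstituted benzoate may also be slow. The fallback replaces polar cleavage by a pericyclic opening; it sets out from 22 and returns at 24. Heating 22 in toluene containing methanol (sealed vessel, about 150 °C) should open the four-membered ring by electrocyclic reaction to the ortho-quinoid ketene F7, a process in which only the C1-C4 bond can break. Methanol adds to the ketene to give ester 23, here isolated, and p-TsOH in warm toluene closes it to 24.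

3. Step 11. The enolate 16 may lose silanolate from C3 to give an unsaturated ester, silylation may occur at carbon, and 17 may hydrolyse during isolation. The fallback uses a dianion in which elimination is shut off; it sets out from hydroxy ester 14 (step 10 is omitted) and returns at 21. Two equivalents of LiN(iPr)2 give the dilithium alkoxide enolate F8, whose leaving group would have to be an oxide dianion. TBSCl (2.5 equiv) with DMPU silylates both oxygens to the (Z)-isomer F9 of 17. F9 is used in step 12 in place of 17 and should give the same 21, since the double-bond geometry is not carried into any stereocentre that is kept.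

4. Step 9. The acidic cobalt hydride in methanol may exchange or remove the dioxolane, the Lewis acidic cobalt species may isomerise the epoxide to a ketone, and conversion under pressure may stall. The fallback builds the ester carbon by oxidative cleavage instead of carbonylation; it sets out from 13 and returns at 15. Vinylmagnesium bromide with CuI (cat.) opens 13 to the homoallylic alcohol F10, and TBSCl with imidazole gives the silyl ether F11. Ozonolysis (O3, CH2Cl2, −78 °C; PPh3) gives the aldehyde F12. Pinnick oxidation (NaClO2, NaH2PO4, 2-methylbut-2-ene) gives the acid F13, and MeI with K2CO3 in DMF gives 15.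

5. Step 15. Cleavage may also reach the C6 methyl ether or stop short, and the C6' ketone consumes Lewis acid. The fallback removes both methyl groups and puts one back; it sets out from 24 and returns at 25. Excess BBr3 in CH2Cl2 gives the 6,8-dihydroxy lactone F14. One equivalent of MeI with K2CO3 in acetone should then methylate only the C6 hydroxyl, because the C8 hydroxyl is held in a hydrogen bond to the lactone carbonyl.

## Further compounds

F1 | step 12 | 1-bromo-3,5-dimethoxybenzene | COc1cc(Br)cc(OC)c1
F2 | step 12 | 3,5-dimethoxyphenylmagnesium bromide | COc1cc([Mg]Br)cc(OC)c1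
F3 | step 12 | (2R)-1-(3,5-dimethoxyphenyl)-7-(2-pentyl-1,3-dioxolan-2-yl)heptan-2-ol | COc1cc(OC)cc(C[C@H](O)CCCCCC2(CCCCC)OCCO2)c1
F4 | step 12 | (2R)-1-(2-bromo-3,5-dimethoxyphenyl)-7-(2-pentyl-1,3-dioxolan-2-yl)heptan-2-ol | COc1cc(OC)c(Br)c(C[C@H](O)CCCCCC2(CCCCC)OCCO2)c1
F5 | step 12 | dilithio species: lithium (2R)-1-(2-lithio-3,5-dimethoxyphenyl)-7-(2-pentyl-1,3-dioxolan-2-yl)heptan-2-olate | COc1cc(OC)c([Li])c(C[C@H](O[Li])CCCCCC2(CCCCC)OCCO2)c1
F6 | step 12 | 2-[(2R)-2-hydroxy-7-(2-pentyl-1,3-dioxolan-2-yl)heptyl]-4,6-dimethoxybenzoic acid | COc1cc(OC)c(C(O)=O)c(C[C@H](O)CCCCCC2(CCCCC)OCCO2)c1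
F7 | step 14 | ortho-quinoid ketene from electrocyclic opening of 22 | O=C=C1C(OC)=CC(OC)=CC1=C[C@H](O)CCCCCC(=O)CCCCC
F8 | step 11 | dilithium alkoxide enolate of 14 | CO/C(O[Li])=C/[C@H](O[Li])CCCCCC1(CCCCC)OCCO1
F9 | step 11 | tert-butyl({(1Z,3R)-3-[(tert-butyldimethylsilyl)oxy]-1-methoxy-8-(2-pentyl-1,3-dioxolan-2-yl)oct-1-en-1-yl}oxy)dimethylsilane | CO/C(O[Si](C)(C)C(C)(C)C)=C/[C@H](O[Si](C)(C)C(C)(C)C)CCCCCC1(CCCCC)OCCO1
F10 | step 9 | (4R)-9-(2-pentyl-1,3-dioxolan-2-yl)non-1-en-4-ol | C=CC[C@H](O)CCCCCC1(CCCCC)OCCO1
F11 | step 9 | tert-butyldimethyl{[(4R)-9-(2-pentyl-1,3-dioxolan-2-yl)non-1-en-4-yl]oxy}silane | C=CC[C@H](O[Si](C)(C)C(C)(C)C)CCCCCC1(CCCCC)OCCO1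
F12 | step 9 | (3R)-3-[(tert-butyldimethylsilyl)oxy]-8-(2-pentyl-1,3-dioxolan-2-yl)octanal | O=CC[C@H](O[Si](C)(C)C(C)(C)C)CCCCCC1(CCCCC)OCCO1
F13 | step 9 | (3R)-3-[(tert-butyldimethylsilyl)oxy]-8-(2-pentyl-1,3-dioxolan-2-yl)octanoic acid | OC(=O)C[C@H](O[Si](C)(C)C(C)(C)C)CCCCCC1(CCCCC)OCCO1
F14 | step 15 | (3R)-6,8-dihydroxy-3-(6-oxoundecyl)-3,4-dihydroisocoumarin | CCCCCC(=O)CCCCC[C@@H]1Cc2cc(O)cc(O)c2C(=O)O1
A1 | alternative 1 | (3R)-6,8-dimethoxy-3-[5-(2-pentyl-1,3-dioxolan-2-yl)pentyl]-3,4-dihydroisocoumarin | COc1cc(OC)c2c(c1)C[C@@H](CCCCCC1(CCCCC)OCCO1)OC2=O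
A2 | alternative 1 | racemic 5,7-dimethoxy-2-[5-(2-pentyl-1,3-dioxolan-2-yl)pentyl]indan-1-one | COc1cc(OC)c2c(c1)CC(CCCCCC1(CCCCC)OCCO1)C2=O
A3 | alternative 1 | 6,8-dimethoxy-3-[5-(2-pentyl-1,3-dioxolan-2-yl)pentyl]chroman-2-one | COc1cc(OC)c2OC(=O)C(CCCCCC3(CCCCC)OCCO3)Cc2c1
A4 | alternative 2 | 7-hydroxy-2,2-dimethyl-5-{(2R)-2-[(tert-butyldimethylsilyl)oxy]-7-(2-pentyl-1,3-dioxolan-2-yl)heptyl}-4H-1,3-benzodioxin-4-one | CC1(C)OC(=O)c2c(C[C@H](O[Si](C)(C)C(C)(C)C)CCCCCC3(CCCCC)OCCO3)cc(O)cc2O1
A5 | alternative 2 | 6-{(6R)-6-[(tert-butyldimethylsilyl)oxy]-2,4-dioxo-11-(2-pentyl-1,3-dioxolan-2-yl)undecyl}-2,2-dimethyl-4H-1,3-dioxin-4-one | CC1(C)OC(=O)C=C(CC(=O)CC(=O)C[C@H](O[Si](C)(C)C(C)(C)C)CCCCCC2(CCCCC)OCCO2)O1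
A6 | alternative 3 | methyl 2-hydroxy-4-methoxy-6-{(2R)-2-[(tert-butyldimethylsilyl)oxy]-7-(2-pentyl-1,3-dioxolan-2-yl)heptyl}benzoate | COC(=O)c1c(O)cc(OC)cc1C[C@H](O[Si](C)(C)C(C)(C)C)CCCCCC1(CCCCC)OCCO1
A7 | alternative 3 | methyl (5R)-5-[(tert-butyldimethylsilyl)oxy]-10-(2-pentyl-1,3-dioxolan-2-yl)dec-2-ynoate | COC(=O)C#CC[C@H](O[Si](C)(C)C(C)(C)C)CCCCCC1(CCCCC)OCCO1
A8 | alternative 3 | 1,3-dimethoxy-1-(trimethylsilyloxy)buta-1,3-diene | COC(=C)C=C(OC)O[Si](C)(C)C
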